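The strategy rests on one feature of the single benzene ring. The neighbouring carbons C2 and C3 (C1 bears the CH2N carbon) hold the same atom, Br, beside the catechol oxygens on C4 and C5, so both C–Br bonds are cut together back to a C2–C3 aryne, for which the sense of addition cannot matter.
The aryne comes from a C2–SiMe3/C3–OTf pair. The triflate oxygen is the third ring oxygen of bought 3-hydroxy-4,5-dimethoxybenzaldehyde, and silicon reaches C2 by ortho-bromination, bromine–lithium exchange and O-to-C silyl migration.
The HO2C–CH2CH2–C(O)–NH chain is cut at the benzylic C–N bond to succinimide (Mitsunobu). The imide carries no N–H through the aryne step and is opened by hydroxide afterwards; BBr3 cleavage of the two methyl ethers comes last.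
Ring order: no ring is built. The benzene ring and the five-membered imide ring are bought, and the imide ring is opened in the penultimate step.

Key step: step 7

Assumption: 3-hydroxy-4,5-dimethoxybenzaldehyde and succinimide are taken as catalogue compounds; ring positions are counted throughout from C1, the carbon bearing the benzylic carbon, so the bromines of the target sit on C2/C3 and its oxygens on C4/C5.

Step 1
Reactants: 1 3-hydroxy-4,5-dimethoxybenzaldehyde
Product: 2 2-bromo-3-hydroxy-4,5-dimethoxybenzaldehyde
Conditions: NBS (1.0 equiv, slow addition), i-Pr2NH (10 mol %), CH2Cl2, 0 °C, dark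
Reagents that add atoms: N-bromosuccinimide, O=C1CCC(=O)N1Br
Why: Electrophilic aromatic bromination with amine-mediated ortho delivery: the N-bromoamine made in situ is hydrogen-bonded to the phenol and hands bromine to its only free ortho carbon, C2, which is also para to the C5 methoxy group and corresponds to the site at which isovanillin brominates, and an NOE from the remaining ring hydrogen to both CHO and OMe should confirm the assignment.

Step 2
Reactants: 2 2-bromo-3-hydroxy-4,5-dimethoxybenzaldehyde
Product: 3 2-bromo-3-(hydroxymethyl)-5,6-dimethoxyphenol (2-bromo-3-hydroxy-4,5-dimethoxybenzyl alcohol)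
Conditions: NaBH4 (1.5 equiv), MeOH, 0 °C; aq NH4Cl
Reagents that add atoms: none
Why: Borohydride reduction of an aryl aldehyde, which leaves the aryl bromide, the phenol and the methyl ethers untouched.

Step 3
Reactants: 3 2-bromo-3-(hydroxymethyl)-5,6-dimethoxyphenol
Product: 4 2-bromo-4,5-dimethoxy-3-(trimethylsilyloxy)benzyl trimethylsilyl ether
Conditions: HMDS (2 equiv), (NH4)2SO4 (cat.), THF, reflux; evaporate, use crude
Reagents that add atoms: hexamethyldisilazane, C[Si](C)(C)N[Si](C)(C)C
Why: O-silylation of both hydroxyl groups with HMDS gives only ammonia beside the product, so the moisture-sensitive bis-silyl ether can go on after evaporation without aqueous work-up.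

Step 4
Reactants: 4 2-bromo-4,5-dimethoxy-3-(trimethylsilyloxy)benzyl trimethylsilyl ether
Product: 7 3-hydroxy-4,5-dimethoxy-2-(trimethylsilyl)benzyl alcohol, via C2 aryllithium 5 (not isolated), via lithium phenoxide 6 (not isolated)
Conditions: n-BuLi (1.1 equiv), THF, −78 °C to rt; then MeOH, K2CO3 (cat.), rt; aq NH4Cl
Reagents that add atoms: none
Why: Bromine–lithium exchange followed by retro-Brook (O-to-C) silyl migration, the standard entry to o-silylphenols: carbanion 5 lies between two O–SiMe3 groups, the 1,3-shift from the phenol oxygen gives 6, a competing 1,4-shift from the benzylic oxygen would put the same silicon on the same carbon, and base-catalysed methanolysis of the O–Si bond that remains brings either course to 7 without the acid that could protodesilylate this electron-rich ring.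

Step 5
Reactants: 7 3-hydroxy-4,5-dimethoxy-2-(trimethylsilyl)benzyl alcohol
Product: 8 5-(hydroxymethyl)-2,3-dimethoxy-6-(trimethylsilyl)phenyl trifluoromethanesulfonate
Conditions: PhNTf2 (1.05 equiv), K2CO3 (1.5 equiv), MeCN, 0 °C to rt
Reagents that add atoms: N-phenylbis(trifluoromethanesulfonimide), O=S(=O)(C(F)(F)F)N(c1ccccc1)S(=O)(=O)C(F)(F)F
Why: Chemoselective O-triflation: carbonate deprotonates only the phenol and PhNTf2 passes its triflyl group to phenoxides but not to neutral primary alcohols, while room temperature and the absence of fluoride or crown ether keep the new silyl triflate from releasing the aryne early.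

Step 6
Reactants: 8 5-(hydroxymethyl)-2,3-dimethoxy-6-(trimethylsilyl)phenyl trifluoromethanesulfonate; 9 succinimide
Product: 10 N-[4,5-dimethoxy-3-(trifluoromethylsulfonyloxy)-2-(trimethylsilyl)benzyl]succinimide
Conditions: PPh3 (1.3 equiv), DIAD (1.3 equiv), THF, 0 °C to rt
Reagents that add atoms: none
Why: Mitsunobu reaction: succinimide (pKa about 9.6) is acidic enough for the phosphine–azodicarboxylate betaine and displaces the primary benzylic oxyphosphonium ion by SN2 under neutral, fluoride-free conditions that leave the SiMe3/OTf pair intact and give a nitrogen without N–H.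

Step 7
Reactants: 10 N-[4,5-dimethoxy-3-(trifluoromethylsulfonyloxy)-2-(trimethylsilyl)benzyl]succinimide
Product: 13 N-(2,3-dibromo-4,5-dimethoxybenzyl)succinimide, via C2-C3 aryne 11 (not isolated), via C3 aryl anion 12 (not isolated)
Conditions: CsF (3 equiv, flame-dried), n-Bu4NBr (4 equiv, dried), BrCCl2CCl2Br (3 equiv), 4 Å MS, MeCN–toluene 1:2, 0 °C to rt, dark, Ar
Reagents that add atoms: tetrabutylammonium bromide, CCCC[N+](CCCC)(CCCC)CCCC.[Br-]; 1,2-dibromo-1,1,2,2-tetrachloroethane, BrC(Cl)(Cl)C(Cl)(Cl)Br
Why: Proposed new method: desilylation at C2 by fluoride expels the neighbouring C3 triflate, so the triple bond of 11 can sit nowhere but between C2 and C3; a bromide ion then attacks this bent, electrophilic bond (C2 is the expected site, since the C4 methoxy group distorts the aryne and lends inductive support to negative charge on C3), and carbanion 12 pulls Br+ off BrCCl2CCl2Br, which falls apart to Cl2C=CCl2 and a fresh bromide ion, making the halide a chain carrier. Nearest known reaction types are the insertion of arynes from o-silylaryl triflates into the I–I bond of iodine, the dihalogenation of thermally made arynes by Br2 or by CuCl2/CuBr2-based reagents, and the halophilic quench of aryl anions by polyhaloalkanes; their combination to place two bromines on a pentasubstituted aryne is untested. The step closes no ring and creates no stereocentre. Orientation is of no consequence, because the opposite sense of addition leads to the same compound 13. The selectivity that matters is chemoselectivity, namely bromide attack and bromine transfer ahead of proton pick-up by 12, ahead of addition of fluoride or an imide carbonyl oxygen to 11, and ahead of electrophilic attack of the donor at C6–H or at the C2–Si bond of 10; the substrate contributes a nitrogen without hydrogen, no hydroxyl group and a single ring hydrogen that is not adjacent to the aryne carbons. The conditions add dryness, MeCN thinned with toluene to lower the concentration of its weakly acidic C–H bonds and to slow the dissolution of CsF, a large excess of dissolved bromide, and a donor free of molecular bromine.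

Step 8
Reactants: 13 N-(2,3-dibromo-4,5-dimethoxybenzyl)succinimide
Product: 15 4-[(2,3-dibromo-4,5-dimethoxybenzyl)amino]-4-oxobutanoic acid, via lithium carboxylate 14 (not isolated)
Conditions: LiOH·H2O (1.5 equiv), THF–H2O 3:1, 0 °C to rt; then 1 M HCl to pH 2
Reagents that add atoms: lithium hydroxide, [Li+].[OH-]
Why: Imide hydrolysis: hydroxide adds to one of the two equivalent imide carbonyl groups and the ring opens to carboxylate 14, whose charge shields the remaining secondary amide from further hydrolysis, and doing this before the phenols are freed keeps a catechol away from aerobic base.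

Step 9
Reactants: 15 4-[(2,3-dibromo-4,5-dimethoxybenzyl)amino]-4-oxobutanoic acid
Product: 17 4-[(2,3-dibromo-4,5-dihydroxybenzyl)amino]-4-oxobutanoic acid (CNP0116984.0), via cyclic bromoborate 16 (not isolated)
Conditions: BBr3 (6 equiv), CH2Cl2, −78 °C to rt, Ar; then degassed ice-water, EtOAc extraction under Ar
Reagents that add atoms: none
Why: Lewis-acid cleavage of aryl methyl ethers with BBr3, the usual closing step for 2,3-dibromo-4,5-dimethoxybenzyl compounds: each coordinated ether loses MeBr, borate 16 is hydrolysed on quenching, the two bromines slow ionisation of the benzylic C–N bond, and the extra reagent covers the acid and amide oxygens.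

Compound list
1 | 3-hydroxy-4,5-dimethoxybenzaldehyde | O=Cc1cc(O)c(OC)c(OC)c1 | starting material
2 | 2-bromo-3-hydroxy-4,5-dimethoxybenzaldehyde | O=Cc1cc(OC)c(OC)c(O)c1Br | intermediate
3 | 2-bromo-3-(hydroxymethyl)-5,6-dimethoxyphenol | OCc1cc(OC)c(OC)c(O)c1Br | intermediate
4 | 2-bromo-4,5-dimethoxy-3-(trimethylsilyloxy)benzyl trimethylsilyl ether | C[Si](C)(C)OCc1cc(OC)c(OC)c(O[Si](C)(C)C)c1Br | intermediate
5 | C2 aryllithium from 4 (not isolated) | [Li]c1c(CO[Si](C)(C)C)cc(OC)c(OC)c1O[Si](C)(C)C | intermediate
6 | lithium 5,6-dimethoxy-2-(trimethylsilyl)-3-[(trimethylsilyloxy)methyl]phenoxide (not isolated) | [Li+].[O-]c1c(OC)c(OC)cc(CO[Si](C)(C)C)c1[Si](C)(C)C | intermediate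
7 | 3-hydroxy-4,5-dimethoxy-2-(trimethylsilyl)benzyl alcohol | OCc1cc(OC)c(OC)c(O)c1[Si](C)(C)C | intermediate
8 | 5-(hydroxymethyl)-2,3-dimethoxy-6-(trimethylsilyl)phenyl trifluoromethanesulfonate | OCc1cc(OC)c(OC)c(OS(=O)(=O)C(F)(F)F)c1[Si](C)(C)C | intermediate
9 | succinimide | O=C1CCC(=O)N1 | starting material
10 | N-[4,5-dimethoxy-3-(trifluoromethylsulfonyloxy)-2-(trimethylsilyl)benzyl]succinimide | O=C1CCC(=O)N1Cc1cc(OC)c(OC)c(OS(=O)(=O)C(F)(F)F)c1[Si](C)(C)C | intermediate
11 | N-(2,3-didehydro-4,5-dimethoxybenzyl)succinimide, the C2–C3 aryne (not isolated) | O=C1CCC(=O)N1CC2=CC(OC)=C(OC)C#C2 | intermediate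
12 | 2-bromo-3-carbanion from bromide addition to 11, drawn as the cesium salt (not isolated) | [Cs+].O=C1CCC(=O)N1Cc1cc(OC)c(OC)[c-]c1Br | intermediate
13 | N-(2,3-dibromo-4,5-dimethoxybenzyl)succinimide | O=C1CCC(=O)N1Cc1cc(OC)c(OC)c(Br)c1Br | intermediate
14 | lithium 4-[(2,3-dibromo-4,5-dimethoxybenzyl)amino]-4-oxobutanoate (not isolated) | [Li+].[O-]C(=O)CCC(=O)NCc1cc(OC)c(OC)c(Br)c1Br | intermediate
15 | 4-[(2,3-dibromo-4,5-dimethoxybenzyl)amino]-4-oxobutanoic acid | O=C(O)CCC(=O)NCc1cc(OC)c(OC)c(Br)c1Br | intermediate
16 | cyclic B-bromo catechol borate of 17, drawn without the boron held by the acid and amide oxygens (not isolated) | O=C(O)CCC(=O)NCc1cc2OB(Br)Oc2c(Br)c1Br | intermediate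
17 | 4-[(2,3-dibromo-4,5-dihydroxybenzyl)amino]-4-oxobutanoic acid, CNP0116984.0 | O=C(O)CCC(=O)NCc1cc(O)c(O)c(Br)c1Br | target

Total step count: 9. Longest linear sequence: 9 steps (1 to 17); succinimide 9 enters as bought.

Steps most likely to fail

Step 7 is the only step beyond known chemistry. Several processes could take over:
- The aryl anion could be protonated faster than bromine is transferred.
- Fluoride or an imide carbonyl oxygen could capture the aryne.
- The bromine donor could attack the C–Si bond or C6 electrophilically before fluoride acts.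

The fallback drops the aryne and uses the established bromination route to this ring pattern. It sets out from succinimide 9 and comes back at 13.
- Bought vanillin is brominated with Br2 in AcOH to 5-bromovanillin F1.
- More Br2 and Fe powder in the same solvent brominate para to the methoxy group to give 5,6-dibromovanillin F2.
- MeI/K2CO3 in DMF gives 2,3-dibromo-4,5-dimethoxybenzaldehyde F3.
- NaBH4 in MeOH gives (2,3-dibromo-4,5-dimethoxyphenyl)methanol F4.
- The Mitsunobu conditions of step 6 join F4 to 9 to give 13, after which steps 8 and 9 follow unchanged.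

Step 1 may show poor site selectivity, because C6 is para to the hydroxyl group and ortho to a methoxy group and can compete with C2. Double bromination is also possible. The fallback puts silicon on C2 directly by directed ortho-metalation, so no bromine is needed. It sets out from 1 and comes back at 7.
- Compound 1 is O-carbamoylated (ClC(O)NEt2, K2CO3, MeCN, reflux) to 5-formyl-2,3-dimethoxyphenyl diethylcarbamate F5.
- NaBH4 in MeOH reduces it to 5-(hydroxymethyl)-2,3-dimethoxyphenyl diethylcarbamate F6.
- F6 is treated with s-BuLi (2.2 equiv)/TMEDA in THF at −78 °C. The carbamate is the strongest director on the ring, its only free ortho carbon is C2, and the lithium alkoxide arm supports the same site, so the C2,O-dilithio species F7 should form.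
- Excess TMSCl gives the C,O-bis(trimethylsilyl) carbamate F8.
- K2CO3/MeOH removes the O-silyl group to give 5-(hydroxymethyl)-2,3-dimethoxy-6-(trimethylsilyl)phenyl diethylcarbamate F9.
- LiAlH4 in THF cleaves the carbamate to give 7.

Step 4 could fail in three ways. n-BuLi could attack the aryl O–Si bond, the aryllithium could be protonated or butylated before silicon migrates, or the electron-rich o-silylphenol could protodesilylate during work-up or on silica. The fallback gives up the migration and brings silicon from outside onto a preformed polyanion. It sets out from 3 and comes back at 7.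
- Compound 3 is deprotonated twice with n-BuLi (2 equiv) in THF at −78 °C and exchanged with t-BuLi (2 equiv) to the O,O,C2-trilithio species F10.
- Excess TMSCl gives the tris(trimethylsilyl) compound F11.
- K2CO3/MeOH strips the two O-silyl groups to give 7, which is carried into step 5 without chromatography.

Further compounds
F1 | step 7 | 5-bromovanillin | O=Cc1cc(OC)c(O)c(Br)c1
F2 | step 7 | 5,6-dibromovanillin | O=Cc1cc(OC)c(O)c(Br)c1Br
F3 | step 7 | 2,3-dibromo-4,5-dimethoxybenzaldehyde | O=Cc1cc(OC)c(OC)c(Br)c1Br
F4 | step 7 | (2,3-dibromo-4,5-dimethoxyphenyl)methanol | OCc1cc(OC)c(OC)c(Br)c1Br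
F5 | step 1 | 5-formyl-2,3-dimethoxyphenyl diethylcarbamate | O=Cc1cc(OC)c(OC)c(OC(=O)N(CC)CC)c1
F6 | step 1 | 5-(hydroxymethyl)-2,3-dimethoxyphenyl diethylcarbamate | OCc1cc(OC)c(OC)c(OC(=O)N(CC)CC)c1
F7 | step 1 | C2,O-dilithio species | [Li]OCc1cc(OC)c(OC)c(OC(=O)N(CC)CC)c1[Li]
F8 | step 1 | C,O-bis(trimethylsilyl) carbamate | C[Si](C)(C)OCc1cc(OC)c(OC)c(OC(=O)N(CC)CC)c1[Si](C)(C)C
F9 | step 1 | 5-(hydroxymethyl)-2,3-dimethoxy-6-(trimethylsilyl)phenyl diethylcarbamate | OCc1cc(OC)c(OC)c(OC(=O)N(CC)CC)c1[Si](C)(C)C
F10 | step 4 | O,O,C2-trilithio species | [Li]OCc1cc(OC)c(OC)c(O[Li])c1[Li]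
F11 | step 4 | tris(trimethylsilyl) compound | C[Si](C)(C)OCc1cc(OC)c(OC)c(O[Si](C)(C)C)c1[Si](C)(C)C
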